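**Plan**
- Retrosynthesis: (a) open the pyranone at the lactone O4–C5 bond and cut C6=C7 (Z-olefination of a C7 aldehyde, itself a cleaved mannose C5–C6 glycol); (b) trace the anti C3' benzoate back, with inversion, to a syn C3'–B bond; (c) cut C2'–C3' by a 1,2-metallate shift into an (E)-alkenyl pinacol boronate and metalated (R)-methyloxirane; (d) cut B–C2' and C2–H back to a silylacetylene and D-mannonolactone diacetonide.
- Forward: the tetrahydrofuran ring is the furanose ring of D-mannose throughout; the alkyne is put on C2 (steps 1–4) and turned into the alkenyl boronate (step 5), the three-carbon chain end is joined (step 6), its oxygen pattern is finished (steps 7–8), and the pyranone ring is closed last (steps 9–11).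
- Enabling feature: C3' (OBz) and C4' (OH, CH3) are a vicinal dioxygenated pair ending in a methyl group, i.e. an opened methyloxirane whose CH2 carbon has gained one C–C and one C–heteroatom bond. A lithiated oxirane is a carbenoid for exactly this, and the strain of its three-membered ring drives the alkenyl shift from boron to C3'.
- Stereochemistry: C3, C3a, C7a come from C2, C3, C4 of D-mannose; C2 from exo-face hydride delivery (step 3); C4' from (R)-methyloxirane; C3' from trans-lithiation, retentive borylation and invertive migration (step 6), then retentive oxidation and invertive Mitsunobu benzoylation. The E-alkene comes from syn-hydroboration, the Z-enoate from Still–Gennari olefination.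

Key step: step 6

Remark: sugar locants C1–C6 are used for mannose-derived intermediates (target C2, C3, C3a, C7a, C7 = sugar C1, C2, C3, C4, C5) and primed locants C1'–C5' for the pentenyl chain (C1' on the ring); tert-butyldimethylsilyl triflate is assumed to act as triethylsilyl triflate does in the known epoxide homologation.

Step 1
Reactants: 1 2,3:5,6-di-O-isopropylidene-α-D-mannofuranose
Product: 2 2,3:5,6-di-O-isopropylidene-D-mannono-1,4-lactone
Conditions: DMSO, Ac2O, rt
Reagents that add atoms: none
Why: Albright–Goldman (activated-DMSO) oxidation of the anomeric lactol should give the γ-lactone without touching the acetonides or any stereocenter.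

Step 2
Reactants: 2 2,3:5,6-di-O-isopropylidene-D-mannono-1,4-lactone; 3 ethynyltrimethylsilane
Product: 5 2,3:5,6-di-O-isopropylidene-1-C-[(trimethylsilyl)ethynyl]-D-mannofuranose (hemiketal; anomeric mixture), via lithium (trimethylsilyl)acetylide 4 (not isolated)
Conditions: 3, n-BuLi, THF, −78 °C; then 2, −78 °C; AcOH quench
Reagents that add atoms: none
Why: 1,2-addition of a lithium acetylide to a γ-lactone should stop at the hemiketal because the tetrahedral lithium alkoxide does not collapse at −78 °C; the new anomeric center is erased in step 3.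

Step 3
Reactants: 5 2,3:5,6-di-O-isopropylidene-1-C-[(trimethylsilyl)ethynyl]-D-mannofuranose
Product: 7 [(2,3:5,6-di-O-isopropylidene-β-D-mannofuranosyl)ethynyl]trimethylsilane (alkynyl cis to O2, O3 and C5; C1 S), via furanosyl oxocarbenium ion 6 (not isolated)
Conditions: Et3SiH, BF3·OEt2 (promoter), CH2Cl2, −78 → −40 °C
Reagents that add atoms: none
Why: Lewis-acid ionization of the hemiketal and silane reduction of the oxocarbenium ion (reductive deoxygenation of a lactol, the lactone route to C-glycosides) should deliver hydride to C1 from the convex α-face, anti to the cis-fused 2,3-dioxolane and the C4 side chain, which places the alkynyl group on the β-face and gives the all-cis tetrahydrofuran.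

Step 4
Reactants: 7 [(2,3:5,6-di-O-isopropylidene-β-D-mannofuranosyl)ethynyl]trimethylsilane
Product: 8 (2,3:5,6-di-O-isopropylidene-β-D-mannofuranosyl)ethyne
Conditions: K2CO3 (cat.), MeOH, rt
Reagents that add atoms: none
Why: base-catalyzed methanolysis of the C(sp)–Si bond (protodesilylation) should free the terminal alkyne, the acetonides being stable to carbonate in methanol.

Step 5
Reactants: 8 (2,3:5,6-di-O-isopropylidene-β-D-mannofuranosyl)ethyne
Product: 9 2-[(E)-2-(2,3:5,6-di-O-isopropylidene-β-D-mannofuranosyl)ethenyl]-4,4,5,5-tetramethyl-1,3,2-dioxaborolane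
Conditions: pinacolborane, Cp2Zr(H)Cl (cat.), Et3N (cat.), CH2Cl2, 50 °C
Reagents that add atoms: pinacolborane, B1OC(C)(C)C(C)(C)O1
Why: zirconium-catalyzed hydroboration of a terminal alkyne (syn-hydrozirconation, then Zr-to-B exchange) should place boron on the terminal carbon and give only the E-alkenyl boronate.

Step 6
Reactants: 9 2-[(E)-2-(2,3:5,6-di-O-isopropylidene-β-D-mannofuranosyl)ethenyl]-4,4,5,5-tetramethyl-1,3,2-dioxaborolane; 10 (R)-2-methyloxirane
Product: 13 2-[(1E,3R,4R)-4-[(tert-butyldimethylsilyl)oxy]-1-(2,3:5,6-di-O-isopropylidene-β-D-mannofuranosyl)pent-1-en-3-yl]-4,4,5,5-tetramethyl-1,3,2-dioxaborolane, via [(2R,3R)-3-methyloxiran-2-yl]lithium 11 (not isolated), via lithium alkenyl(oxiranyl)pinacolatoborate 12 (not isolated)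
Conditions: 10 (excess), lithium 2,2,6,6-tetramethylpiperidide (from the amine and n-BuLi; added to 9 + 10), THF, −30 °C; then t-BuMe2SiOTf, −30 °C → rt
Reagents that add atoms: tert-butyldimethylsilyl trifluoromethanesulfonate, CC(C)(C)[Si](C)(C)OS(=O)(=O)C(F)(F)F
Why: Proposed new method: the amide base should remove the oxirane CH2 hydrogen trans to the methyl group of 10 in the presence of 9, the oxiranyllithium 11 is captured at boron with retention to give ate complex 12, and O-silylation of the oxirane oxygen then triggers a 1,2-shift of the alkenyl group from boron to the oxirane carbon, anti to the breaking C–O bond, so that release of the three-membered ring's strain drives formation of the C2'–C3' bond. The closest known reaction types are the homologation of alkyl and aryl pinacol boronic esters with lithiated terminal epoxides (a 1,2-metallate rearrangement giving syn-β-silyloxy boronic esters) and the lithiation–borylation of alkenyl boronic esters with lithiated carbamates, which shows that sp2 groups migrate readily and that α-substituted allylic pinacol boronates are configurationally and regiochemically stable; what is new is an alkenyl migrating group on an oxiranyl boronate. No ring is closed; the oxirane is opened. The new stereocenter C3' (R, bearing boron) is fixed stereospecifically by trans-lithiation, retentive borylation and invertive migration, C4' (R) is carried over unchanged from 10, and the E-alkene is kept because the alkenyl group migrates with retention of geometry. The step needs deprotonation of the epoxide in preference to the allylic C1–H of 9, and alkenyl migration in preference to migration of a pinacol oxygen or to boron–oxygen elimination of the β-oxido boronate; generation of 11 at −30 °C beside the hindered pinacol ester, the high migratory aptitude of an sp2 carbon and immediate capping of the alkoxide as its silyl ether should secure these.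

Step 7
Reactants: 13 2-[(1E,3R,4R)-4-[(tert-butyldimethylsilyl)oxy]-1-(2,3:5,6-di-O-isopropylidene-β-D-mannofuranosyl)pent-1-en-3-yl]-4,4,5,5-tetramethyl-1,3,2-dioxaborolane
Product: 14 (1E,3R,4R)-4-[(tert-butyldimethylsilyl)oxy]-1-(2,3:5,6-di-O-isopropylidene-β-D-mannofuranosyl)pent-1-en-3-ol
Conditions: H2O2 (30% aq), NaOH (2 M aq), THF, 0 °C
Reagents that add atoms: hydrogen peroxide, OO
Why: oxidation of the C–B bond by hydroperoxide (1,2-shift of carbon from boron to oxygen) should proceed with retention and without allylic transposition, giving the syn (3'R,4'R) monosilylated diol.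

Step 8
Reactants: 14 (1E,3R,4R)-4-[(tert-butyldimethylsilyl)oxy]-1-(2,3:5,6-di-O-isopropylidene-β-D-mannofuranosyl)pent-1-en-3-ol; 15 benzoic acid
Product: 17 (1E,3S,4R)-4-[(tert-butyldimethylsilyl)oxy]-1-(2,3:5,6-di-O-isopropylidene-β-D-mannofuranosyl)pent-1-en-3-yl benzoate, via alkoxytriphenylphosphonium benzoate 16 (not isolated)
Conditions: 15, PPh3, i-PrO2CN=NCO2i-Pr, toluene, −20 °C → rt
Reagents that add atoms: none
Why: Mitsunobu esterification should displace the oxyphosphonium group by benzoate in an SN2 step with inversion at C3', turning the syn alcohol into the anti (3'S,4'R) benzoate of the target while installing the ester; SN1 and SN2' paths are disfavored because the allyl cation would be flanked by two oxygen-bearing carbons and C1' is shielded by the ring.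

Step 9
Reactants: 17 (1E,3S,4R)-4-[(tert-butyldimethylsilyl)oxy]-1-(2,3:5,6-di-O-isopropylidene-β-D-mannofuranosyl)pent-1-en-3-yl benzoate
Product: 19 (1E,3S,4R)-4-[(tert-butyldimethylsilyl)oxy]-1-(2,3-O-isopropylidene-β-D-lyxo-pentodialdo-1,4-furanosyl)pent-1-en-3-yl benzoate (C5 aldehyde), via 5,6-diol 18 (not isolated)
Conditions: H5IO6, EtOAc, rt
Reagents that add atoms: none
Why: periodic acid in ethyl acetate should hydrolyze the terminal dioxolane selectively over the ring-fused 2,3-acetonide and cleave the liberated glycol in the same flask (acetal hydrolysis, then glycol cleavage), giving the aldehyde under non-basic conditions that leave C4 unepimerized.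

Step 10
Reactants: 19 (1E,3S,4R)-4-[(tert-butyldimethylsilyl)oxy]-1-(2,3-O-isopropylidene-β-D-lyxo-pentodialdo-1,4-furanosyl)pent-1-en-3-yl benzoate; 20 methyl bis(2,2,2-trifluoroethyl)phosphonoacetate
Product: 22 methyl (Z)-5,6-dideoxy-2,3-O-isopropylidene-β-D-lyxo-hept-5-enofuranuronate carrying at C1 the (1E,3S,4R)-3-(benzoyloxy)-4-[(tert-butyldimethylsilyl)oxy]pent-1-en-1-yl group, via potassium phosphonoacetate carbanion 21 (not isolated)
Conditions: 20, KN(SiMe3)2, 18-crown-6, THF, −78 °C; then 19, −78 °C
Reagents that add atoms: none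
Why: Still–Gennari olefination should give the Z-enoate by fast, irreversible collapse of the kinetic adduct of the trifluoroethyl phosphonate anion, and the weakly basic pre-formed anion at −78 °C should leave the benzoate and the α-alkoxy center C4 intact.

Step 11
Reactants: 22 methyl (Z)-5,6-dideoxy-2,3-O-isopropylidene-β-D-lyxo-hept-5-enofuranuronate carrying at C1 the (1E,3S,4R)-3-(benzoyloxy)-4-[(tert-butyldimethylsilyl)oxy]pent-1-en-1-yl group
Product: 24 (1E,3S,4R)-4-hydroxy-1-[(2S,3R,3aR,7aR)-3-hydroxy-5-oxo-2,3,3a,7a-tetrahydro-5H-furo[3,2-b]pyran-2-yl]pent-1-en-3-yl benzoate (target), via triol methyl ester 23 (not isolated)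
Conditions: CF3CO2H/H2O (9:1), 0 °C → rt
Reagents that add atoms: none
Why: acid hydrolysis should remove the 2,3-acetonide and the silyl ether, and the freed C3 hydroxyl, cis to the Z-enoate arm on C4, should close the six-membered unsaturated lactone by acid-catalyzed transesterification (lactonization), while the C2 hydroxyl, which could only form a seven-membered ring, stays free.

**Compound list**
1 | 2,3:5,6-di-O-isopropylidene-α-D-mannofuranose | O[C@H]1O[C@H]([C@H]2COC(C)(C)O2)[C@@H]3OC(C)(C)O[C@H]13 | starting material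
2 | 2,3:5,6-di-O-isopropylidene-D-mannono-1,4-lactone | O=C1O[C@H]([C@H]2COC(C)(C)O2)[C@@H]3OC(C)(C)O[C@H]13 | intermediate
3 | ethynyltrimethylsilane | C#C[Si](C)(C)C | starting material
4 | lithium (trimethylsilyl)acetylide | [Li]C#C[Si](C)(C)C | intermediate (not isolated)
5 | 2,3:5,6-di-O-isopropylidene-1-C-[(trimethylsilyl)ethynyl]-D-mannofuranose (hemiketal; anomeric mixture) | OC1(C#C[Si](C)(C)C)O[C@H]([C@H]2COC(C)(C)O2)[C@@H]3OC(C)(C)O[C@H]13 | intermediate
6 | 2,3:5,6-di-O-isopropylidene-1-C-[(trimethylsilyl)ethynyl]-D-mannofuranosyl oxocarbenium ion | C[Si](C)(C)C#CC1=[O+][C@H]([C@H]2COC(C)(C)O2)[C@@H]3OC(C)(C)O[C@H]13 | intermediate (not isolated)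
7 | [(2,3:5,6-di-O-isopropylidene-β-D-mannofuranosyl)ethynyl]trimethylsilane | C[Si](C)(C)C#C[C@@H]1O[C@H]([C@H]2COC(C)(C)O2)[C@@H]3OC(C)(C)O[C@H]13 | intermediate
8 | (2,3:5,6-di-O-isopropylidene-β-D-mannofuranosyl)ethyne | C#C[C@@H]1O[C@H]([C@H]2COC(C)(C)O2)[C@@H]3OC(C)(C)O[C@H]13 | intermediate
9 | 2-[(E)-2-(2,3:5,6-di-O-isopropylidene-β-D-mannofuranosyl)ethenyl]-4,4,5,5-tetramethyl-1,3,2-dioxaborolane | CC1(C)OB(/C=C/[C@@H]2O[C@H]([C@H]3COC(C)(C)O3)[C@@H]4OC(C)(C)O[C@H]24)OC1(C)C | intermediate
10 | (R)-2-methyloxirane | C[C@@H]1CO1 | starting material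
11 | [(2R,3R)-3-methyloxiran-2-yl]lithium (lithium trans to methyl) | C[C@H]1O[C@@H]1[Li] | intermediate (not isolated)
12 | lithium [(E)-2-(2,3:5,6-di-O-isopropylidene-β-D-mannofuranosyl)ethenyl][(2R,3R)-3-methyloxiran-2-yl]pinacolatoborate | C[C@H]1O[C@@H]1[B-]2(OC(C)(C)C(C)(C)O2)/C=C/[C@@H]3O[C@H]([C@H]4COC(C)(C)O4)[C@@H]5OC(C)(C)O[C@H]35.[Li+] | intermediate (not isolated)
13 | 2-[(1E,3R,4R)-4-[(tert-butyldimethylsilyl)oxy]-1-(2,3:5,6-di-O-isopropylidene-β-D-mannofuranosyl)pent-1-en-3-yl]-4,4,5,5-tetramethyl-1,3,2-dioxaborolane | C[C@@H](O[Si](C)(C)C(C)(C)C)[C@H](B1OC(C)(C)C(C)(C)O1)/C=C/[C@@H]2O[C@H]([C@H]3COC(C)(C)O3)[C@@H]4OC(C)(C)O[C@H]24 | intermediate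
14 | (1E,3R,4R)-4-[(tert-butyldimethylsilyl)oxy]-1-(2,3:5,6-di-O-isopropylidene-β-D-mannofuranosyl)pent-1-en-3-ol | C[C@@H](O[Si](C)(C)C(C)(C)C)[C@H](O)/C=C/[C@@H]1O[C@H]([C@H]2COC(C)(C)O2)[C@@H]3OC(C)(C)O[C@H]13 | intermediate
15 | benzoic acid | OC(=O)c1ccccc1 | starting material
16 | triphenylphosphonium ether of 14 at O3', benzoate salt | C[C@@H](O[Si](C)(C)C(C)(C)C)[C@H](O[P+](c1ccccc1)(c1ccccc1)c1ccccc1)/C=C/[C@@H]1O[C@H]([C@H]2COC(C)(C)O2)[C@@H]3OC(C)(C)O[C@H]13.[O-]C(=O)c1ccccc1 | intermediate (not isolated)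
17 | (1E,3S,4R)-4-[(tert-butyldimethylsilyl)oxy]-1-(2,3:5,6-di-O-isopropylidene-β-D-mannofuranosyl)pent-1-en-3-yl benzoate | C[C@@H](O[Si](C)(C)C(C)(C)C)[C@H](/C=C/[C@@H]1O[C@H]([C@H]2COC(C)(C)O2)[C@@H]3OC(C)(C)O[C@H]13)OC(=O)c1ccccc1 | intermediate
18 | (1E,3S,4R)-4-[(tert-butyldimethylsilyl)oxy]-1-(2,3-O-isopropylidene-β-D-mannofuranosyl)pent-1-en-3-yl benzoate (5,6-diol) | C[C@@H](O[Si](C)(C)C(C)(C)C)[C@H](/C=C/[C@@H]1O[C@H]([C@H](O)CO)[C@@H]2OC(C)(C)O[C@H]12)OC(=O)c1ccccc1 | intermediate (not isolated)
19 | (1E,3S,4R)-4-[(tert-butyldimethylsilyl)oxy]-1-(2,3-O-isopropylidene-β-D-lyxo-pentodialdo-1,4-furanosyl)pent-1-en-3-yl benzoate | C[C@@H](O[Si](C)(C)C(C)(C)C)[C@H](/C=C/[C@@H]1O[C@H](C=O)[C@@H]2OC(C)(C)O[C@H]12)OC(=O)c1ccccc1 | intermediate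
20 | methyl bis(2,2,2-trifluoroethyl)phosphonoacetate | COC(=O)CP(=O)(OCC(F)(F)F)OCC(F)(F)F | starting material
21 | potassium salt of the carbanion of 20 | [K+].COC(=O)[CH-]P(=O)(OCC(F)(F)F)OCC(F)(F)F | intermediate (not isolated)
22 | methyl (Z)-5,6-dideoxy-2,3-O-isopropylidene-β-D-lyxo-hept-5-enofuranuronate carrying at C1 the (1E,3S,4R)-3-(benzoyloxy)-4-[(tert-butyldimethylsilyl)oxy]pent-1-en-1-yl group | C[C@@H](O[Si](C)(C)C(C)(C)C)[C@H](/C=C/[C@@H]1O[C@H](/C=C\C(=O)OC)[C@@H]2OC(C)(C)O[C@H]12)OC(=O)c1ccccc1 | intermediate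
23 | methyl (Z)-5,6-dideoxy-β-D-lyxo-hept-5-enofuranuronate carrying at C1 the (1E,3S,4R)-3-(benzoyloxy)-4-hydroxypent-1-en-1-yl group (triol) | C[C@@H](O)[C@H](/C=C/[C@@H]1O[C@H](/C=C\C(=O)OC)[C@H](O)[C@@H]1O)OC(=O)c1ccccc1 | intermediate (not isolated)
24 | (1E,3S,4R)-4-hydroxy-1-[(2S,3R,3aR,7aR)-3-hydroxy-5-oxo-2,3,3a,7a-tetrahydro-5H-furo[3,2-b]pyran-2-yl]pent-1-en-3-yl benzoate | C[C@@H](O)[C@H](/C=C/[C@@H]1O[C@@H]2C=CC(=O)O[C@@H]2[C@@H]1O)OC(=O)c1ccccc1 | target

Total step count: 11. Longest linear sequence: 11 steps (1 → 24); compounds 3, 10, 15 and 20 are purchased.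

**Steps most likely to fail**

Step 6 (proposed new method). The amide base may deprotonate 9 at C1 (γ to boron, followed by β-alkoxide elimination) faster than it lithiates 10, or the β-oxido boronate may lose boron and oxygen to a diene before it is silylated. The fallback uses known chemistry, sets out from 9 and returns at 17. Iododeboronation (NaOH, then I2, THF) should give, with retention, (E)-1-iodo-2-(2,3:5,6-di-O-isopropylidene-β-D-mannofuranosyl)ethene F1. Separately, methyl (R)-lactate is silylated (t-BuMe2SiCl, imidazole) to methyl (R)-2-[(tert-butyldimethylsilyl)oxy]propanoate F2 and reduced (i-Bu2AlH, CH2Cl2, −78 °C) to (R)-2-[(tert-butyldimethylsilyl)oxy]propanal F3. Nozaki–Hiyama–Kishi coupling of F1 with F3 (CrCl2, catalytic NiCl2, DMSO) should give mainly the 3',4'-anti alcohol (1E,3S,4R)-4-[(tert-butyldimethylsilyl)oxy]-1-(2,3:5,6-di-O-isopropylidene-β-D-mannofuranosyl)pent-1-en-3-ol F4, by non-chelated addition anti to the silyloxy group. Benzoylation (PhCOCl, pyridine) then gives 17. The minor syn epimer of this coupling is compound 14 itself and is taken to 17 by step 8, so both epimers converge.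

Step 8. SN2 displacement at the carbinol flanked by the silyloxy carbon may be slow, so that elimination or allylic transposition of the activated alcohol takes over. The fallback sets out from 14 and returns at 17. Oxidation with Dess–Martin periodinane should give the enone (1E,4R)-4-[(tert-butyldimethylsilyl)oxy]-1-(2,3:5,6-di-O-isopropylidene-β-D-mannofuranosyl)pent-1-en-3-one F5. Corey–Bakshi–Shibata reduction with the (S)-B-methyl oxazaborolidine, (S)-1-methyl-3,3-diphenyltetrahydro-1H,3H-pyrrolo[1,2-c][1,3,2]oxazaborole, and catecholborane, the alkenyl group acting as the large substituent, should give the (3'S) alcohol F4 of the first fallback, and PhCOCl/pyridine gives 17.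

Step 3. Hydride delivery to the alkynyl-stabilized cation may show poor facial selectivity, or the Lewis acid may remove the terminal acetonide. The fallback sets the C1 configuration by SN2 ring closure instead; it sets out from 5 and returns at 7. Chelation-controlled reduction of the open hydroxy-ynone form of 5 with Zn(BH4)2 (Et2O, −20 °C) should give (3R)-1,2-dideoxy-4,5:7,8-di-O-isopropylidene-1-C-(trimethylsilyl)-D-glycero-D-talo-oct-1-ynitol F6, with the new hydroxyl anti to the C4 oxygen. p-Toluenesulfonyl chloride in pyridine should sulfonylate the propargylic hydroxyl selectively to the 3-O-tosylate F7, which is displaced in situ by the C6 hydroxyl (5-exo-tet, inversion) to give 7.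

**Further compounds**
F1 | step 6 | (E)-1-iodo-2-(2,3:5,6-di-O-isopropylidene-β-D-mannofuranosyl)ethene | I/C=C/[C@@H]1O[C@H]([C@H]2COC(C)(C)O2)[C@@H]3OC(C)(C)O[C@H]13
F2 | step 6 | methyl (R)-2-[(tert-butyldimethylsilyl)oxy]propanoate | C[C@@H](O[Si](C)(C)C(C)(C)C)C(=O)OC
F3 | step 6 | (R)-2-[(tert-butyldimethylsilyl)oxy]propanal | C[C@@H](O[Si](C)(C)C(C)(C)C)C=O
F4 | step 6 | (1E,3S,4R)-4-[(tert-butyldimethylsilyl)oxy]-1-(2,3:5,6-di-O-isopropylidene-β-D-mannofuranosyl)pent-1-en-3-ol | C[C@@H](O[Si](C)(C)C(C)(C)C)[C@@H](O)/C=C/[C@@H]1O[C@H]([C@H]2COC(C)(C)O2)[C@@H]3OC(C)(C)O[C@H]13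
F5 | step 8 | (1E,4R)-4-[(tert-butyldimethylsilyl)oxy]-1-(2,3:5,6-di-O-isopropylidene-β-D-mannofuranosyl)pent-1-en-3-one | C[C@@H](O[Si](C)(C)C(C)(C)C)C(=O)/C=C/[C@@H]1O[C@H]([C@H]2COC(C)(C)O2)[C@@H]3OC(C)(C)O[C@H]13
F6 | step 3 | (3R)-1,2-dideoxy-4,5:7,8-di-O-isopropylidene-1-C-(trimethylsilyl)-D-glycero-D-talo-oct-1-ynitol | C[Si](C)(C)C#C[C@@H](O)[C@H]1OC(C)(C)O[C@H]1[C@H](O)[C@H]2COC(C)(C)O2
F7 | step 3 | 3-O-(p-toluenesulfonyl) derivative of F6 | C[Si](C)(C)C#C[C@@H](OS(=O)(=O)c1ccc(C)cc1)[C@H]1OC(C)(C)O[C@H]1[C@H](O)[C@H]2COC(C)(C)O2
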